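**Assumptions**
- Both stereocentres are (R). The syncarpyl carbon outranks the aryl carbon, which outranks iPr, which outranks H. The two halves of the molecule are constitutionally identical, so the (R,S) diastereomer is meso.
- Which TRIP enantiomer gives the (R,R) product in Step 4 has to be established by screening.
- Syncarpic acid and the product are drawn as enols, as in the target.
- Solvents, bases, molecular sieves, resin, BF3·OEt2 and aqueous work-ups appear only in the conditions. The catalyst SMILES does not encode the axial descriptor.

## Retrosynthesis
1. Disconnect both aryl–CH(iPr) bonds as a two-fold Friedel–Crafts/Michael addition. This gives hexanoylphloroglucinol and 2 equiv of isobutylidene-syncarpic acid, which comes from syncarpic acid and isobutyraldehyde.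
2. A chiral phosphoric acid sets both CH(iPr) centres in one operation. The two additions are independent, so the meso (R,S) diastereomer absorbs most of the enantiomeric error (Horeau amplification), and chromatography removes it.
3. Hexanoylphloroglucinol comes from BF3-mediated acylation of phloroglucinol with hexanoic acid.
4. Syncarpic acid comes from exhaustive dearomatising C-methylation of phloroglucinol. This is the only step that builds the cyclohexanetrione ring, and no ring is formed after it.

## Route

**Step 1**
Reactants: **1** phloroglucinol; **2** hexanoic acid
Product: **3** 2,4,6-trihydroxyhexanophenone (hexanoylphloroglucinol)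
Conditions: BF3·OEt2 (neat), 80 °C, 4 h; then aq. NaOAc
Reagents that add atoms: none
Why: BF3-mediated Friedel–Crafts acylation of the very electron-rich ring stops at the mono-ketone because the BF2-chelated aryl ketone is deactivated, and the NaOAc work-up releases the free ketone; no stereocentres.

**Step 2**
Reactants: **1** phloroglucinol; **4** methyl iodide
Product: **5** syncarpic acid (2,2,4,4-tetramethylcyclohexane-1,3,5-trione, enol form)
Conditions: MeI (4.4 equiv), NaOMe (4.4 equiv), MeOH, reflux, 6 h; then aq. HCl
Reagents that add atoms: methyl iodide, CI
Why: Iterative enolate C-alkylation (SN2) of the trione tautomer of phloroglucinol gives the 2,2,4,4-tetramethyl trione. Base extraction removes the neutral hexamethyl by-product, and recrystallisation or chromatography removes the pentamethyl by-product; no stereocentres.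

**Step 3**
Reactants: **5** syncarpic acid; **6** isobutyraldehyde
Product: **7** 4,4,6,6-tetramethyl-2-(2-methylpropylidene)cyclohexane-1,3,5-trione
Conditions: **6** (1.5 equiv), Amberlyst A-21 (free base), 4 Å MS, CH2Cl2, 0 °C, 3 h; filter, concentrate below 20 °C, use at once
Reagents that add atoms: none
Why: Knoevenagel condensation. Filtering off the solid base leaves no soluble amine to cause a racemic background reaction or to quench the phosphoric acid, and the volatile excess aldehyde is removed on evaporation; no stereocentres.

**Step 4 (key step)**
Reactants: **3** hexanoylphloroglucinol; **7** (2.6 equiv); **8** TRIP, 3,3'-bis(2,4,6-triisopropylphenyl)-1,1'-binaphthyl-2,2'-diyl hydrogen phosphate (10 mol%), using the enantiomer that gives (R,R)-**9**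
Product: **9** Myrtucommulone F, (R,R)
Conditions: **8** (10 mol%), 4 Å MS, CH2Cl2/toluene 1:1, –20 °C, 96 h; then SiO2 chromatography (hexanes/EtOAc + 0.5% AcOH) to remove the meso (R,S) diastereomer
Reagents that add atoms: none
Why: Proposed new method: the phosphoric acid P–OH activates the trione carbonyls of the alkylidene acceptor while the P=O binds a phloroglucinol OH, so the C3/C5 arene carbon attacks one enantioface of the alkylidene in a Friedel–Crafts/Michael addition that sets each CH(iPr) centre, and the closest known reaction type is CPA-catalysed Friedel–Crafts alkylation of phenols and naphthols with alkylidene 1,3-dicarbonyls and o-quinone methides; what is new is the 2-acylphloroglucinol donor, the aliphatic β-branched tetramethylcyclohexanetrione acceptor, and the two-fold addition at the two homotopic C–H sites, and because the two centres are set independently the C2-symmetric (R,R) isomer is enriched by Horeau amplification while the meso isomer is removed by chromatography.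

## Compound list
1 | phloroglucinol (benzene-1,3,5-triol) | Oc1cc(O)cc(O)c1 | starting material
2 | hexanoic acid | CCCCCC(=O)O | starting material
3 | 2,4,6-trihydroxyhexanophenone | CCCCCC(=O)c1c(O)cc(O)cc1O | intermediate
4 | methyl iodide | CI | starting material
5 | syncarpic acid (enol form) | OC1=CC(=O)C(C)(C)C(=O)C1(C)C | intermediate
6 | isobutyraldehyde | CC(C)C=O | starting material
7 | 4,4,6,6-tetramethyl-2-(2-methylpropylidene)cyclohexane-1,3,5-trione | CC(C)C=C1C(=O)C(C)(C)C(=O)C(C)(C)C1=O | intermediate
8 | TRIP, chiral phosphoric acid catalyst (axial configuration not encoded in the SMILES) | O=P1(O)Oc2c(-c3c(C(C)C)cc(C(C)C)cc3C(C)C)cc3ccccc3c2-c2c(O1)c(-c1c(C(C)C)cc(C(C)C)cc1C(C)C)cc1ccccc21 | starting material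
9 | Myrtucommulone F | CCCCCC(=O)c1c(O)c([C@H](C2=C(O)C(C)(C)C(=O)C(C)(C)C2=O)C(C)C)c(O)c([C@H](C2=C(O)C(C)(C)C(=O)C(C)(C)C2=O)C(C)C)c1O | target
F1 | (R)-TRIP, chiral phosphoric acid catalyst for the Step 3 fallback (axial (R), not encoded in the SMILES) | O=P1(O)Oc2c(-c3c(C(C)C)cc(C(C)C)cc3C(C)C)cc3ccccc3c2-c2c(O1)c(-c1c(C(C)C)cc(C(C)C)cc1C(C)C)cc1ccccc21 | starting material

## Step count
- Total steps: 4.
- Longest linear sequence: 3 (phloroglucinol → **5** → **7** → **9**).

## Three steps most likely to fail
1. **Step 4 (proposed new method).** The electrophilic alkylidene trione may react in a racemic background reaction, catalysed by the acidic triketone product. The er may be low, or retro-Michael may erode it.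
   - Fallback (known chemistry): run the racemic three-component Knoevenagel–Michael of **3**, **5** and **6** with piperidinium acetate, as used for myrtucommulone-type bis-adducts. Remove the meso diastereomer on silica. Resolve the (R,R)/(S,S) pair by preparative chiral-phase HPLC or by crystallising diastereomeric quinine salts of the acidic triketone.
2. **Step 3.** The aliphatic alkylidene trione **7** may isomerise to the deconjugated enol, dimerise, or add a second syncarpic acid on isolation.
   - Fallback: do not isolate the acceptor. Convert **3** with isobutyraldehyde and PhSO2Na/acid into the bench-stable bis(α-sulfonylalkyl) phenol. Generate the bis-o-quinone methide in situ with base and trap it with syncarpic acid under the chiral phosphoric acid (R)-TRIP (**F1**).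
3. **Step 2.** Over- and under-methylation of phloroglucinol can give a modest yield of **5**.
   - Fallback: buy commercial syncarpic acid, or run the methylation in two stages with purification of the intermediate between them.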